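**Plan**

1. Numbering: lactone O1, C2(=O), C3=C4, C5H2, C6; side chain C1'–C10' counted from the ring (cis C1'=C2', OH on C4', C6', C8', phenyl on C10').
2. Enabling feature: C6, the only ring stereocentre, lies between O1 and C5H2 and carries the unsaturated C1'–C2' unit, while C2–C3=C4–C5 is a four-carbon chain oxidised at C2; the ring is therefore the formal adduct of a C6 aldehyde and a 1-oxygenated butadiene.
3. Retrosynthesis: lactone C2=O back to a methyl acetal and the Z alkene back to an alkyne; then C5–C6 and O1–C2 are cut together (oxa-[4+2]) to an ynal and (E)-1-methoxybuta-1,3-diene; the ynal is cut at C6–C1' (formyl), C3'–C4' (propargyl), C5'–C6' and C7'–C8' (allyl) back to 3-phenylpropanal.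
4. Forward: the chain grows from the phenyl end (allylation, allylation, propargylation, with silylation and ozonolysis between), the alkyne is formylated, the single ring arises in the cycloaddition, and semi-hydrogenation, acetal oxidation and desilylation finish.
5. Stereochemistry: C8' and C6' from BINOL/Ti(OiPr)4-catalysed allylations ((S)- then (R)-ligand, 6',8'-anti), C4' from a chiral phosphoric acid-catalysed allenylboration (4',6'-syn), C6 from a chiral CrCl Schiff-base catalyst (trivalent chromium), the Z alkene from syn addition of H2.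

Key step: step 10

Assumption: each chiral catalyst is taken to attack the same aldehyde face as it does with simple aliphatic aldehydes (in particular the chromium complex from (1S,2R)-1-amino-2-indanol is expected to give 6S); should a model reaction show the opposite sense at any of these steps, the antipodal catalyst is used.

**Route**

Step 1
Reactants: 1 3-phenylpropanal; 2 allyltributylstannane
Product: 4 (3R)-1-phenylhex-5-en-3-ol, via tributylstannyl ether 3 (not isolated)
Conditions: (S)-1,1'-bi-2-naphthol [(S)-BINOL] (10 mol %), Ti(OiPr)4 (10 mol %), 4 Å MS, CH2Cl2, −20 °C; then sat. aq. NaHCO3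
Reagents that add atoms: none
Why: Keck asymmetric allylation: the BINOL–Ti(OiPr)4 Lewis acid binds the aldehyde and the allylstannane adds through an open transition state to the one exposed carbonyl face, which with the (S)-ligand and an unbranched aliphatic aldehyde should give the (R)-carbinol that becomes C8', the O–Sn bond of 3 being hydrolysed on work-up.

Step 2
Reactants: 4 (3R)-1-phenylhex-5-en-3-ol
Product: 5 tert-butyldimethyl{[(3R)-1-phenylhex-5-en-3-yl]oxy}silane
Conditions: TBSCl, imidazole, DMF, rt
Reagents that add atoms: tert-butyldimethylsilyl chloride (TBSCl), CC(C)(C)[Si](C)(C)Cl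
Why: Imidazole-promoted silylation of a secondary alcohol (silyl ether formation) proceeds without touching the alkene, and the non-chelating TBS ether should survive every later step up to the final fluoride treatment.

Step 3
Reactants: 5 tert-butyldimethyl{[(3R)-1-phenylhex-5-en-3-yl]oxy}silane
Product: 7 (3R)-3-[(tert-butyldimethylsilyl)oxy]-5-phenylpentanal, via secondary ozonide 6 (not isolated)
Conditions: O3, CH2Cl2, −78 °C; then PPh3, −78 °C to rt
Reagents that add atoms: ozone, [O-][O+]=O
Why: Ozonolysis with reductive work-up cleaves the only alkene to the aldehyde and formaldehyde, the phenyl ring and the silyl ether being inert to ozone at −78 °C when the gas is stopped at first persistence of the blue colour, and the β-silyloxy aldehyde is carried on without chromatography to avoid elimination.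

Step 4
Reactants: 7 (3R)-3-[(tert-butyldimethylsilyl)oxy]-5-phenylpentanal; 2 allyltributylstannane
Product: 9 (4R,6R)-6-[(tert-butyldimethylsilyl)oxy]-8-phenyloct-1-en-4-ol, via tributylstannyl ether 8 (not isolated)
Conditions: (R)-BINOL (10 mol %), Ti(OiPr)4 (10 mol %), 4 Å MS, CH2Cl2, −20 °C; then sat. aq. NaHCO3
Reagents that add atoms: none
Why: Second Keck asymmetric allylation, now with the (R)-ligand so that the opposite carbonyl face is attacked, should set C6' anti to C8', catalyst control being reinforced by the modest intrinsic 1,3-anti preference of β-silyloxy aldehydes in open Lewis-acid transition states.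

Step 5
Reactants: 9 (4R,6R)-6-[(tert-butyldimethylsilyl)oxy]-8-phenyloct-1-en-4-ol
Product: 10 (4R,6R)-4,6-bis[(tert-butyldimethylsilyl)oxy]-8-phenyloct-1-ene
Conditions: TBSCl, imidazole, DMF, rt
Reagents that add atoms: tert-butyldimethylsilyl chloride (TBSCl), CC(C)(C)[Si](C)(C)Cl
Why: Same silyl ether formation as in step 2, giving a second non-chelating, ozone-stable TBS ether on the secondary C6' hydroxyl.

Step 6
Reactants: 10 (4R,6R)-4,6-bis[(tert-butyldimethylsilyl)oxy]-8-phenyloct-1-ene
Product: 12 (3S,5R)-3,5-bis[(tert-butyldimethylsilyl)oxy]-7-phenylheptanal, via secondary ozonide 11 (not isolated)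
Conditions: O3, CH2Cl2, −78 °C; then PPh3, −78 °C to rt
Reagents that add atoms: ozone, [O-][O+]=O
Why: Same ozonolysis with reductive work-up as in step 3, unmasking the aldehyde carbon that becomes C4' while both silyl ethers, both stereocentres (neither is alpha to the carbonyl) and the phenyl ring are untouched.

Step 7
Reactants: 12 (3S,5R)-3,5-bis[(tert-butyldimethylsilyl)oxy]-7-phenylheptanal; 13 allenylboronic acid pinacol ester
Product: 15 (4R,6R,8R)-6,8-bis[(tert-butyldimethylsilyl)oxy]-10-phenyldec-1-yn-4-ol, via pinacol borate ester 14 (not isolated)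
Conditions: (R)-3,3'-bis(2,4,6-triisopropylphenyl)-1,1'-binaphthyl-2,2'-diyl hydrogen phosphate [(R)-TRIP] (10 mol %), 4 Å MS, toluene, 0 °C; then aqueous work-up
Reagents that add atoms: none
Why: Chiral phosphoric acid-catalysed propargylboration of an aldehyde with an allenylboronate: gamma attack of the allenyl unit through a closed six-membered chair transition state, organised by hydrogen bonds from the acid to a boronate oxygen and from the formyl hydrogen to P=O, delivers the terminal alkyne directly and should place the new C4' carbinol syn to C6' under control of the (R)-catalyst, the closed transition state minimising the opposing 1,3-anti bias of the substrate.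

Step 8
Reactants: 15 (4R,6R,8R)-6,8-bis[(tert-butyldimethylsilyl)oxy]-10-phenyldec-1-yn-4-ol
Product: 16 (4R,6S,8R)-4,6,8-tris[(tert-butyldimethylsilyl)oxy]-10-phenyldec-1-yne
Conditions: TBSCl, imidazole, DMF, rt
Reagents that add atoms: tert-butyldimethylsilyl chloride (TBSCl), CC(C)(C)[Si](C)(C)Cl
Why: Third silyl ether formation on the secondary homopropargylic hydroxyl (conditions as in step 2), which leaves the terminal alkyne C–H free for the next step and gives the uniformly protected triol.

Step 9
Reactants: 16 (4R,6S,8R)-4,6,8-tris[(tert-butyldimethylsilyl)oxy]-10-phenyldec-1-yne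
Product: 19 (5R,7S,9R)-5,7,9-tris[(tert-butyldimethylsilyl)oxy]-11-phenylundec-2-ynal, via lithium acetylide 17 (not isolated), via lithium amino alkoxide 18 (not isolated)
Conditions: n-BuLi, THF, −78 °C; DMF, −78 to 0 °C; inverse quench into cold aq. KH2PO4/t-BuOMe
Reagents that add atoms: N,N-dimethylformamide (DMF), CN(C)C=O
Why: Formylation of a lithium acetylide with DMF (alkyne deprotonation then acyl substitution), in which the tetrahedral amino alkoxide 18 persists until the inverse quench into phosphate buffer so that the base-sensitive ynal, whose new carbonyl carbon becomes C6, is never exposed to strong base that could isomerise it or eliminate the C4' silyloxy group.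

Step 10
Reactants: 19 (5R,7S,9R)-5,7,9-tris[(tert-butyldimethylsilyl)oxy]-11-phenylundec-2-ynal; 20 (E)-1-methoxybuta-1,3-diene
Product: 21 (2R,6S)-2-methoxy-6-{(4R,6S,8R)-4,6,8-tris[(tert-butyldimethylsilyl)oxy]-10-phenyldec-1-yn-1-yl}-5,6-dihydro-2H-pyran
Conditions: 20 (3 equiv), CrCl(C27H29NO2) [dianionic tridentate Schiff base of (1S,2R)-1-amino-2-indanol and 3-(1-adamantyl)-2-hydroxy-5-methylbenzaldehyde; trivalent chromium] (5 mol %), 4 Å MS, minimal t-BuOMe, rt
Reagents that add atoms: none
Why: Oxa-Diels–Alder (hetero-[4+2]) cycloaddition: the chromium centre (trivalent chromium) binds the aldehyde oxygen of 19 and the s-cis diene 20 adds in a concerted, asynchronous transition state in which the C5–C6 bond (diene terminus to carbonyl carbon) forms ahead of O1–C2. The closest known reaction type is the cycloaddition of 1-alkoxybuta-1,3-dienes with aldehydes, conjugated ynals among them, catalysed by CrCl complexes of tridentate aminoindanol Schiff bases. The 5,6-dihydro-2H-pyran ring is closed by the cycloaddition itself, both ring bonds arising suprafacially in one step, so no separate cyclisation mode is involved. C6 is set by the catalyst, whose ligand derived from (1S,2R)-1-amino-2-indanol is expected to expose the aldehyde face leading to 6S while the nearest chain stereocentre C4' is four atoms away; C2 is set by the endo transition state together with the E geometry of the diene (2,6-cis acetal) and is deleted later on oxidation. The step needs aldehyde-face selectivity, endo selectivity and chemoselectivity for C=O over C≡C, and these are secured respectively by the chiral pocket around chromium, by the metal-bound carbonyl lying under the diene, and by the fact that only the carbonyl is Lewis-acid activated while the ynal is slim, linear and has no enolisable alpha hydrogen.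

Step 11
Reactants: 21 (2R,6S)-2-methoxy-6-{(4R,6S,8R)-4,6,8-tris[(tert-butyldimethylsilyl)oxy]-10-phenyldec-1-yn-1-yl}-5,6-dihydro-2H-pyran
Product: 22 (2R,6S)-2-methoxy-6-{(1Z,4R,6S,8R)-4,6,8-tris[(tert-butyldimethylsilyl)oxy]-10-phenyldec-1-en-1-yl}-5,6-dihydro-2H-pyran
Conditions: H2 (1 atm), Pd/CaCO3 poisoned with Pb(OAc)2 (Lindlar catalyst), quinoline, EtOAc, rt
Reagents that add atoms: none
Why: Lindlar semi-hydrogenation: syn addition of one equivalent of H2 on lead-poisoned palladium gives the Z C1'=C2' alkene, the alkyne being adsorbed far more strongly than the ring C3=C4 alkene or the newly formed alkene so that reduction should stop at the diene when hydrogen uptake is monitored, with the allylic acetal, the silyl ethers and C6 untouched.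

Step 12
Reactants: 22 (2R,6S)-2-methoxy-6-{(1Z,4R,6S,8R)-4,6,8-tris[(tert-butyldimethylsilyl)oxy]-10-phenyldec-1-en-1-yl}-5,6-dihydro-2H-pyran
Product: 23 (6S)-6-{(1Z,4R,6S,8R)-4,6,8-tris[(tert-butyldimethylsilyl)oxy]-10-phenyldec-1-en-1-yl}-5,6-dihydro-2H-pyran-2-one
Conditions: pyridinium chlorochromate [C5H5NH][CrO3Cl] (hexavalent chromium), Celite, CH2Cl2, rt
Reagents that add atoms: pyridinium chlorochromate, [O-][Cr](=O)(=O)Cl.c1cc[nH+]cc1
Why: Direct chromium oxidation of a cyclic allylic acetal to the α,β-unsaturated δ-lactone (acetal-to-lactone oxidation): the mildly acidic chlorochromate ionises the methyl acetal to the conjugated oxocarbenium ion, adds at C2 and the chromate ester collapses to the C2 carbonyl with loss of methanol, conditions under which TBS ethers, both alkenes and the C6 stereocentre are expected to persist.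

Step 13
Reactants: 23 (6S)-6-{(1Z,4R,6S,8R)-4,6,8-tris[(tert-butyldimethylsilyl)oxy]-10-phenyldec-1-en-1-yl}-5,6-dihydro-2H-pyran-2-one
Product: 24 (6S)-6-[(1Z,4R,6S,8R)-4,6,8-trihydroxy-10-phenyldec-1-en-1-yl]-5,6-dihydro-2H-pyran-2-one
Conditions: HF·pyridine, pyridine, THF, 0 °C to rt
Reagents that add atoms: none
Why: Fluoride-mediated desilylation removes the three secondary TBS ethers under pyridine-buffered conditions mild enough for the unsaturated lactone, the Z alkene and the allylic C6–O bond, and no stereocentre is involved.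

**Compound list**

1 | 3-phenylpropanal | O=CCCc1ccccc1 | starting material
2 | allyltributylstannane | C=CC[Sn](CCCC)(CCCC)CCCC | starting material
3 | tributyl{[(3R)-1-phenylhex-5-en-3-yl]oxy}stannane (formed in situ) | C=CC[C@H](O[Sn](CCCC)(CCCC)CCCC)CCc1ccccc1 | intermediate
4 | (3R)-1-phenylhex-5-en-3-ol | C=CC[C@H](O)CCc1ccccc1 | intermediate
5 | tert-butyldimethyl{[(3R)-1-phenylhex-5-en-3-yl]oxy}silane | C=CC[C@H](O[Si](C)(C)C(C)(C)C)CCc1ccccc1 | intermediate
6 | 3-{(2R)-2-[(tert-butyldimethylsilyl)oxy]-4-phenylbutyl}-1,2,4-trioxolane (formed in situ, epimers at the ring carbon) | C1(C[C@H](O[Si](C)(C)C(C)(C)C)CCc2ccccc2)OCOO1 | intermediate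
7 | (3R)-3-[(tert-butyldimethylsilyl)oxy]-5-phenylpentanal | O=CC[C@H](O[Si](C)(C)C(C)(C)C)CCc1ccccc1 | intermediate
8 | tributylstannyl ether of 9 (formed in situ) | C=CC[C@@H](O[Sn](CCCC)(CCCC)CCCC)C[C@H](O[Si](C)(C)C(C)(C)C)CCc1ccccc1 | intermediate
9 | (4R,6R)-6-[(tert-butyldimethylsilyl)oxy]-8-phenyloct-1-en-4-ol | C=CC[C@@H](O)C[C@H](O[Si](C)(C)C(C)(C)C)CCc1ccccc1 | intermediate
10 | (4R,6R)-4,6-bis[(tert-butyldimethylsilyl)oxy]-8-phenyloct-1-ene | C=CC[C@@H](O[Si](C)(C)C(C)(C)C)C[C@H](O[Si](C)(C)C(C)(C)C)CCc1ccccc1 | intermediate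
11 | 3-{(2S,4R)-2,4-bis[(tert-butyldimethylsilyl)oxy]-6-phenylhexyl}-1,2,4-trioxolane (formed in situ, epimers at the ring carbon) | C1(C[C@@H](O[Si](C)(C)C(C)(C)C)C[C@H](O[Si](C)(C)C(C)(C)C)CCc2ccccc2)OCOO1 | intermediate
12 | (3S,5R)-3,5-bis[(tert-butyldimethylsilyl)oxy]-7-phenylheptanal | O=CC[C@@H](O[Si](C)(C)C(C)(C)C)C[C@H](O[Si](C)(C)C(C)(C)C)CCc1ccccc1 | intermediate
13 | allenylboronic acid pinacol ester [4,4,5,5-tetramethyl-2-(propa-1,2-dien-1-yl)-1,3,2-dioxaborolane] | C=C=CB1OC(C)(C)C(C)(C)O1 | starting material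
14 | pinacol borate ester of 15 (formed in situ) | C#CC[C@@H](OB1OC(C)(C)C(C)(C)O1)C[C@@H](O[Si](C)(C)C(C)(C)C)C[C@H](O[Si](C)(C)C(C)(C)C)CCc1ccccc1 | intermediate
15 | (4R,6R,8R)-6,8-bis[(tert-butyldimethylsilyl)oxy]-10-phenyldec-1-yn-4-ol | C#CC[C@@H](O)C[C@@H](O[Si](C)(C)C(C)(C)C)C[C@H](O[Si](C)(C)C(C)(C)C)CCc1ccccc1 | intermediate
16 | (4R,6S,8R)-4,6,8-tris[(tert-butyldimethylsilyl)oxy]-10-phenyldec-1-yne | C#CC[C@@H](O[Si](C)(C)C(C)(C)C)C[C@@H](O[Si](C)(C)C(C)(C)C)C[C@H](O[Si](C)(C)C(C)(C)C)CCc1ccccc1 | intermediate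
17 | lithium acetylide of 16 (formed in situ) | [Li]C#CC[C@@H](O[Si](C)(C)C(C)(C)C)C[C@@H](O[Si](C)(C)C(C)(C)C)C[C@H](O[Si](C)(C)C(C)(C)C)CCc1ccccc1 | intermediate
18 | lithium (5R,7S,9R)-1-(dimethylamino)-5,7,9-tris[(tert-butyldimethylsilyl)oxy]-11-phenylundec-2-yn-1-olate (formed in situ, epimers at C1) | CN(C)C(O[Li])C#CC[C@@H](O[Si](C)(C)C(C)(C)C)C[C@@H](O[Si](C)(C)C(C)(C)C)C[C@H](O[Si](C)(C)C(C)(C)C)CCc1ccccc1 | intermediate
19 | (5R,7S,9R)-5,7,9-tris[(tert-butyldimethylsilyl)oxy]-11-phenylundec-2-ynal | O=CC#CC[C@@H](O[Si](C)(C)C(C)(C)C)C[C@@H](O[Si](C)(C)C(C)(C)C)C[C@H](O[Si](C)(C)C(C)(C)C)CCc1ccccc1 | intermediate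
20 | (E)-1-methoxybuta-1,3-diene | CO/C=C/C=C | starting material
21 | (2R,6S)-2-methoxy-6-{(4R,6S,8R)-4,6,8-tris[(tert-butyldimethylsilyl)oxy]-10-phenyldec-1-yn-1-yl}-5,6-dihydro-2H-pyran | CO[C@H]1C=CC[C@@H](C#CC[C@@H](O[Si](C)(C)C(C)(C)C)C[C@@H](O[Si](C)(C)C(C)(C)C)C[C@H](O[Si](C)(C)C(C)(C)C)CCc2ccccc2)O1 | intermediate
22 | (2R,6S)-2-methoxy-6-{(1Z,4R,6S,8R)-4,6,8-tris[(tert-butyldimethylsilyl)oxy]-10-phenyldec-1-en-1-yl}-5,6-dihydro-2H-pyran | CO[C@H]1C=CC[C@@H](/C=C\C[C@@H](O[Si](C)(C)C(C)(C)C)C[C@@H](O[Si](C)(C)C(C)(C)C)C[C@H](O[Si](C)(C)C(C)(C)C)CCc2ccccc2)O1 | intermediate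
23 | (6S)-6-{(1Z,4R,6S,8R)-4,6,8-tris[(tert-butyldimethylsilyl)oxy]-10-phenyldec-1-en-1-yl}-5,6-dihydro-2H-pyran-2-one | O=C1C=CC[C@@H](/C=C\C[C@@H](O[Si](C)(C)C(C)(C)C)C[C@@H](O[Si](C)(C)C(C)(C)C)C[C@H](O[Si](C)(C)C(C)(C)C)CCc2ccccc2)O1 | intermediate
24 | (6S)-6-[(1Z,4R,6S,8R)-4,6,8-trihydroxy-10-phenyldec-1-en-1-yl]-5,6-dihydro-2H-pyran-2-one | O=C1C=CC[C@@H](/C=C\C[C@@H](O)C[C@@H](O)C[C@H](O)CCc2ccccc2)O1 | target

**Step count**

Total steps: 13. Longest linear sequence: 13 steps, from 1 to 24.

**Steps most likely to fail**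

Step 10 (key cycloaddition). The chiral chromium catalyst may discriminate poorly between the two aldehyde faces of the long, silyl-rich ynal, or turnover may be so slow that the ynal decomposes before it is consumed. The fallback sets out from 19 and rejoins the route at 23; it keeps C6 as the aldehyde carbon but forms the ring by metathesis. Keck allylation of 19 with stannane 2 and (S)-BINOL/Ti(OiPr)4 passes through the tributylstannyl ether F1 and, after hydrolytic work-up, should give the propargylic homoallylic alcohol F2 with C6 already (S). Lindlar semi-hydrogenation (Pd/CaCO3 poisoned with Pb(OAc)2, quinoline) then gives the (Z)-dienol F3, and acryloyl chloride/Et3N the acrylate F4. Ring-closing metathesis with the second-generation Grubbs catalyst RuCl2(=CHPh)(PCy3)(H2IMes) in CH2Cl2 at 40 °C joins the terminal alkene to the acrylate, forms C3=C4 and delivers 23 directly at the lactone oxidation level, so steps 11 and 12 are not needed.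

Step 7 (propargylboration). Catalyst control may be too weak in the 1,3-syn sense, which runs against the substrate bias, or uncatalysed background allenylboration may compete, so that C4' is formed as a mixture. The fallback sets out from 9 and rejoins at 16; it sets C4' by substrate control from the C6' hydroxyl, and steps 5 to 8 are not used. Boc2O/DMAP converts 9 into the tert-butyl carbonate F5. IBr in toluene at −85 °C effects iodocarbonate cyclisation through a chair with both substituents equatorial and should give the cis-4,6-disubstituted iodomethyl dioxanone F6, which fixes the 4',6'-syn relationship. K2CO3 in MeOH cleaves the carbonate and closes the terminal epoxide to the syn epoxy alcohol F7. Lithium acetylide–ethylenediamine complex LiC≡CH·H2NCH2CH2NH2 in DMSO opens the epoxide at its CH2 carbon to the alkynyl diol F8; a silyl shift between the C6' and C8' oxygens under these basic conditions would be of no consequence, because all hydroxyls are silylated next. Double silylation with TBSOTf/2,6-lutidine gives 16.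

Step 12 (acetal oxidation). Ionisation of the methyl acetal may be incomplete, the allylic oxocarbenium ion may be attacked at C4 instead of C2, or the chromium reagent may attack the skipped diene or loosen a silyl ether. The fallback sets out from 22 and rejoins at 23; it separates hydrolysis from oxidation and avoids chromium. Pyridinium p-toluenesulfonate in wet acetone hydrolyses the acetal to the lactol F9 (anomer mixture), which, being allylic, is oxidised with MnO2 in CH2Cl2 (or PhI(OAc)2 with catalytic TEMPO) to 23.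

**Further compounds**

F1 | step 10 | tributylstannyl ether of F2 (not isolated) | C=CC[C@H](O[Sn](CCCC)(CCCC)CCCC)C#CC[C@@H](O[Si](C)(C)C(C)(C)C)C[C@@H](O[Si](C)(C)C(C)(C)C)C[C@H](O[Si](C)(C)C(C)(C)C)CCc1ccccc1
F2 | step 10 | (4S,8R,10S,12R)-8,10,12-tris[(tert-butyldimethylsilyl)oxy]-14-phenyltetradec-1-en-5-yn-4-ol | C=CC[C@H](O)C#CC[C@@H](O[Si](C)(C)C(C)(C)C)C[C@@H](O[Si](C)(C)C(C)(C)C)C[C@H](O[Si](C)(C)C(C)(C)C)CCc1ccccc1
F3 | step 10 | (4S,5Z,8R,10S,12R)-8,10,12-tris[(tert-butyldimethylsilyl)oxy]-14-phenyltetradeca-1,5-dien-4-ol | C=CC[C@H](O)/C=C\C[C@@H](O[Si](C)(C)C(C)(C)C)C[C@@H](O[Si](C)(C)C(C)(C)C)C[C@H](O[Si](C)(C)C(C)(C)C)CCc1ccccc1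
F4 | step 10 | (4S,5Z,8R,10S,12R)-8,10,12-tris[(tert-butyldimethylsilyl)oxy]-14-phenyltetradeca-1,5-dien-4-yl prop-2-enoate | C=CC[C@H](OC(=O)C=C)/C=C\C[C@@H](O[Si](C)(C)C(C)(C)C)C[C@@H](O[Si](C)(C)C(C)(C)C)C[C@H](O[Si](C)(C)C(C)(C)C)CCc1ccccc1
F5 | step 7 | tert-butyl (4R,6R)-6-[(tert-butyldimethylsilyl)oxy]-8-phenyloct-1-en-4-yl carbonate | C=CC[C@@H](OC(=O)OC(C)(C)C)C[C@H](O[Si](C)(C)C(C)(C)C)CCc1ccccc1
F6 | step 7 | (4S,6R)-6-{(2R)-2-[(tert-butyldimethylsilyl)oxy]-4-phenylbutyl}-4-(iodomethyl)-1,3-dioxan-2-one | IC[C@@H]1C[C@H](C[C@H](O[Si](C)(C)C(C)(C)C)CCc2ccccc2)OC(=O)O1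
F7 | step 7 | (2R,4R)-4-[(tert-butyldimethylsilyl)oxy]-1-[(2S)-oxiran-2-yl]-6-phenylhexan-2-ol | C1O[C@H]1C[C@@H](O)C[C@H](O[Si](C)(C)C(C)(C)C)CCc1ccccc1
F8 | step 7 | (4R,6R,8R)-8-[(tert-butyldimethylsilyl)oxy]-10-phenyldec-1-yne-4,6-diol | C#CC[C@@H](O)C[C@@H](O)C[C@H](O[Si](C)(C)C(C)(C)C)CCc1ccccc1
F9 | step 12 | (6S)-6-{(1Z,4R,6S,8R)-4,6,8-tris[(tert-butyldimethylsilyl)oxy]-10-phenyldec-1-en-1-yl}-5,6-dihydro-2H-pyran-2-ol (anomer mixture) | OC1C=CC[C@@H](/C=C\C[C@@H](O[Si](C)(C)C(C)(C)C)C[C@@H](O[Si](C)(C)C(C)(C)C)C[C@H](O[Si](C)(C)C(C)(C)C)CCc2ccccc2)O1
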